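The amounts come first: cedar, larch and the flask carry the same L and Q and differ in D.

| setting | cedar | larch | flask |
|---|---|---|---|
| D | 0.34 M (fed, over 40 min) | 0.75 M (fed, over 40 min) | 0.50 M (fed, over 40 min) |
| L | 0.35 M | 0.35 M | 0.350 M |
| Q | 50 mM | 50 mM | 50 mM |
| remark | run made earlier | run made earlier |  |
| time |  |  | 12 h |

- cedar (time / h: D / %, J / %): 3.00: 11, 83; 6.00: 12, 84; 8.00: 4, 87; 12.0: 7, 90; 15.0: 5, 90
- larch (time / h: D / %, J / %): 1.33: 52, 35; 4.00: 44, 41; 6.00: 41, 43; 10.0: 42, 45; 15.0: 42, 40

(standard deviation of a reading: 2 percentage points)

- why nothing more happens at 12 h, or that something still does (it is still moving / no working catalyst is left / L has run out first / all of D has reacted)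
- how much of the D has reacted by 12 h
- how much J there is at 12 h, in percent of the D charged

- the analysis behind the earlier runs scatters by 2 percentage points, standard deviation
- what has gone from D into another species counts as reacted, even if it can come back
- the reaction counts as stopped when no species that holds the D changes by six tenths of a point or more over the second half of the time

Cedar holds 0.35 M of L for 0.34 M of D, and its J reaches 90% at 15.0 h. But larch holds 0.75 M of D on the same L, and its J levels off near 0.320 M while 42% of D stays at 15.0 h. That level is a reading with its scatter. It lies 0.0300 M under the L charge, less than the Q charge, so catalyst forms can hold that L.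

The flask has 0.350 M of L on 0.50 M of D, so at one J per L, L is the limiting reagent. In the flask the L charge over the D charge gives 70.0%: this L ceiling, at one J per L, is the most J in percent of the D charged. Taking off the larch gap, the reckoning here has L running out first in the flask, with J near 64.0%.

The forecast reads: no working catalyst is left, with 73% of D reacted and 63% of J, on the ground that “The catalyst seems to die after about six turnovers”. The two lie close on J and part on the end.

The flask gives: L has run out first, with 74.1% of D reacted and 62.6% of J.

    X ⇌ Z (K = 1.60, k = 3.60 min⁻¹)
    D + E ⇌ X (K = 1.70 L mol⁻¹, k = 15.0 L mol⁻¹ min⁻¹)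
    L + Q → E (k = 1.80 L mol⁻¹ min⁻¹)
    Z ⇌ Q + J (K = 0.500 M, k = 0.350 min⁻¹)
    D ⇌ G (K = 0.340, k = 0.00160 min⁻¹)

The half-life of L by its step with Q, other concentrations held at their charge, is 0.13 h, far shorter than the 12 h of the flask, and at 12.0 h L stands at 0% of its charge against 25.9% of D unbound. J in the flask lies 7.4 percentage points under the ceiling of 70.0%, and the catalyst forms E, X and Z amount to 7.36% of the D charged. With 2.0 M of D and other charges as in the flask, the ceiling is 17.5% and J stands at 16.1%.

The data were computed with constants of no real substance; the scatter is artificial.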